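The trap here is to treat a big excess of coupling partner as a constant supply and to credit the flask with days of reaction ahead of it.

| flask | starting material | coupling partner | remark | time |
|---|---|---|---|---|
| zeta | 0.025 M (in portions, 4) | 0.20 M | run made earlier; portions every 2.0 h |  |
| flask | 0.050 M (in portions, 4) | 0.200 M | the portions of starting material follow each other after 2.0 h, the first at the start | 4.0 d |

zeta run (percent of the starting material charged)

| time / h | target / % | starting material / % |
|---|---|---|
| 0.833 | 0.3 | 22.5 |
| 1.33 | 1.0 | 21.7 |
| 2.00 | 1.3 | 20.8 |
| 2.50 | 1.7 | 45.8 |
| 4.00 | 2.7 | 45.3 |
| 6.00 | 3.6 | 69.9 |
| 10.0 | 4.5 | 95.1 |

(readings scatter by 0.3 percentage points)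

- the reaction counts as stopped when no species that holds the starting material changes by six tenths of a point or more over the second half of the time

- why nothing more happens at 4.0 d, or that something still does (it is still moving / the coupling partner has run out first / all of the starting material has reacted / forward and back rates have come level)
- the target standing at 4.0 d, as a percentage of the starting material charged

The bench habit is to call the excess pseudo-first-order and let every portion fall at the pace of the first. In the zeta run, the first reading gives that pace as 0.126 h⁻¹, so the habit can be tested on the stretch from 2.00 h to 10.0 h:

expected loss of the charge, with the stock held at its share at 2.00 h = 21.0%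
loss read = 0.700%

The loss read is far less than expected, so on these readings the pace fell to roughly 3.33% of the pace first read. Yet, counting one partner per starting material, the reaction had used 0.613% of the partner's charge, so I take the partner to be fading by itself and to be the first charge to run out.

Then, with the portions timed alike, I take the surviving share to depend on the partner charge, not on the charge of starting material, and from the last zeta reading you can carry the decades (powers of ten) of survival lost per molar of partner:

decades lost per molar = 0.0218 / 0.20 M = 0.109 M⁻¹
surviving share in this flask = ten to the power −(0.109 M⁻¹ × 0.200 M) = 95.1%

This flask has twice the zeta charge but the same partner charge, so I expect the last zeta target share, 4.5%.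

The forecast says it is still moving and 5%, calling the end “a slow, continuing trickle”; it differs from my reckoning on the end and little on the number.

The flask gives the coupling partner has run out first and 4.48%.

    starting material + coupling partner → intermediate + by-product (k = 0.920 M⁻¹ h⁻¹)
    intermediate ⇌ target (K = 10.0, k = 0.300 h⁻¹)
    intermediate ⇌ isomer of the product (K = 4.70, k = 0.00700 h⁻¹)
    coupling partner → decomposed reagent (k = 0.930 h⁻¹)

In the flask by 0.250 d, just before the last addition, the coupling partner, the limiting reagent despite its excess, stood at 0.332% of its charge, with nearly all of that charge now decomposed reagent (0.197 M) against 0.00261 M of by-product; by 2.00 d the by-product stood at 0.00264 M while intermediate had gone from 1.55% to 0.451%. Starting material in the flask stands at 94.7% at the asked time, against 95.1% from the decades, and for the neighbour flask with 0.50 M of partner the decades give 88.2%, where that flask holds 88% and target reaches 9.97%.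

The readings stem from a simulated flask for substances that don't exist; scatter was added.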